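**Plan**
1. Retrosynthetic cuts: (a) the bond from C2 of quinone ring B to the phenol oxygen of benzoate ring A; (b) both CH2–CH= bonds of the prenyl groups on C5 and C6 of ring B; (c) the two quinone carbonyls, which go back to aryl methyl ethers.
2. Enabling feature: C5 and C6 are adjacent atoms of ring B, and each bears a ring-bound CH2 attached to an isobutenyl CH=C(CH3)2 unit. Cut (b) therefore leaves an ortho-xylene with all six ring positions filled, whose two methyl groups are the only sites open to radical bromination.
3. Forward, no ring is built. Ring B comes from 2,3-dimethylhydroquinone by methylation, bromination, methoxylation, chlorination of the last ring C–H and twofold benzylic bromination.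
4. Both prenyl chains are joined in one twofold benzylic Suzuki coupling, and the arene is then oxidised to the chloromethoxyquinone.
5. Ring A (methyl 2,4,6-trihydroxybenzoate with two hydroxyls silylated) is attached last by displacement of chloride, followed by desilylation.
6. Stereochemistry: none to set. The target has no stereocentre and both alkenes end in geminal methyl groups.

Key step: step 6

Assumption: where one reagent acts twice on like groups in a single operation (steps 1, 5, 8 and 10), the half-reacted species is taken as part of that one transformation; the two half-coupled bromides of the key step are numbered because the outcome depends on them.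

**Step 1**
Reactants: 1 2,3-dimethylhydroquinone
Product: 2 1,4-dimethoxy-2,3-dimethylbenzene
Conditions: MeI, K2CO3, acetone, reflux, N2
Reagents that add atoms: iodomethane, CI
Why: Williamson O-methylation of both phenols with a carbonate base is routine for hydroquinones once air is excluded, and the para-dimethyl ether later serves as the latent quinone.

**Step 2**
Reactants: 2 1,4-dimethoxy-2,3-dimethylbenzene
Product: 3 1-bromo-2,5-dimethoxy-3,4-dimethylbenzene
Conditions: NBS (1.0 equiv), MeCN, 0 °C to rt
Reagents that add atoms: N-bromosuccinimide, O=C1CCC(=O)N1Br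
Why: Electrophilic aromatic bromination in a polar solvent attacks one of the two equivalent free ring positions, and the bromine introduced slows a second substitution enough for one equivalent of NBS to stop at the monobromide.

**Step 3**
Reactants: 3 1-bromo-2,5-dimethoxy-3,4-dimethylbenzene
Product: 4 1,2,5-trimethoxy-3,4-dimethylbenzene
Conditions: NaOMe, CuBr (cat.), MeOH/DMF, 110 °C
Reagents that add atoms: sodium methoxide, [Na+].[O-]C
Why: Copper-catalysed Ullmann-type methoxylation of an aryl bromide is a standard entry to polymethoxyarenes, and no other group in 3 reacts with methoxide.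

**Step 4**
Reactants: 4 1,2,5-trimethoxy-3,4-dimethylbenzene
Product: 6 1-chloro-2,3,6-trimethoxy-4,5-dimethylbenzene, via aryllithium 5 (not isolated)
Conditions: n-BuLi, THF, 0 °C; then C2Cl6, −78 °C to rt
Reagents that add atoms: hexachloroethane, ClC(Cl)(Cl)C(Cl)(Cl)Cl; n-butyllithium, [Li]CCCC (supplies only the lithium of 5)
Why: Directed ortho-metalation removes the single ring hydrogen, which lies between two coordinating methoxy groups and is lithiated much faster than the benzylic positions, and hexachloroethane then acts as a positive-chlorine donor toward the aryllithium.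

**Step 5**
Reactants: 6 1-chloro-2,3,6-trimethoxy-4,5-dimethylbenzene
Product: 7 1,2-bis(bromomethyl)-4-chloro-3,5,6-trimethoxybenzene
Conditions: NBS (2.1 equiv), AIBN (cat.), PhCF3, reflux
Reagents that add atoms: N-bromosuccinimide, O=C1CCC(=O)N1Br
Why: In this Wohl–Ziegler radical bromination every ring position is occupied, so ring bromination is shut off and hydrogen abstraction can occur only at the two benzylic methyl groups, each of which should stop at CH2Br with about one equivalent of NBS per methyl.

**Step 6**
Reactants: 7 1,2-bis(bromomethyl)-4-chloro-3,5,6-trimethoxybenzene; 8 2-methylprop-1-enylboronic acid pinacol ester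
Product: 11 4-chloro-3,5,6-trimethoxy-1,2-bis(3-methylbut-2-enyl)benzene, via monoprenyl bromide 9 (not isolated), via isomeric monoprenyl bromide 10 (not isolated)
Conditions: 8 (3 equiv), PdCl2(dppf) (5 mol %), K3PO4, THF/H2O (20:1), 60 °C
Reagents that add atoms: none
Why: The cycle opens with oxidative addition of dppf-ligated zerovalent palladium, formed in the flask from PdCl2(dppf), to one CH2–Br bond of 7; the resulting benzylpalladium bromide has only a ring carbon next to the metal-bearing carbon and cannot lose a beta hydride, so it persists until the phosphate-activated boronate 8 hands over its isobutenyl group and reductive elimination forges the CH2–CH= bond. The half-coupled bromides 9 and 10 re-enter the same cycle at the remaining arm and converge on 11. The closest known reaction type is the Suzuki–Miyaura sp3–sp2 coupling of benzylic bromides with alkenylboronates, which has also been run twofold on 1,2-bis(bromomethyl)arenes with other boron partners. No ring is closed and no stereocentre is formed, and because the double bond is brought in intact by 8 and ends in C(CH3)2, neither alkene geometry nor the linear/branched ambiguity of prenyl-metal reagents arises. The selectivity required is benzylic C–Br over aryl C–Cl; it is secured by the weak sp3 C–Br bonds on one side and, on the other, by a chloride that sits on a very electron-rich ring between two methoxy groups and is not attacked by this catalyst at 60 °C. Excess 8 and a minimum of water keep transmetalation ahead of solvolysis of the bromides and of insertion of the second benzylpalladium centre into the first prenyl alkene.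

**Step 7**
Reactants: 11 4-chloro-3,5,6-trimethoxy-1,2-bis(3-methylbut-2-enyl)benzene
Product: 12 2-chloro-3-methoxy-5,6-bis(3-methylbut-2-enyl)cyclohexa-2,5-diene-1,4-dione
Conditions: (NH4)2Ce(NO3)6, MeCN/H2O, 0 °C
Reagents that add atoms: water, O
Why: In this oxidative demethylation two one-electron oxidations of the electron-rich ring and attack of water at the two para-related methoxy-bearing carbons release the para-quinone, a reaction routinely applied to prenylated polymethoxyarenes without harm to trisubstituted alkenes and with a clear preference for the para over the ortho methoxy pair.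

**Step 8**
Reactants: 13 methyl 2,4,6-trihydroxybenzoate
Product: 14 methyl 2,4-bis[(tert-butyldimethylsilyl)oxy]-6-hydroxybenzoate
Conditions: TBSCl (2.1 equiv), imidazole, DMF, 0 °C to rt
Reagents that add atoms: tert-butyldimethylsilyl chloride, CC(C)(C)[Si](C)(C)Cl
Why: Imidazole-promoted silyl ether formation should stop at the bis-ether because the 4-hydroxyl and one ortho hydroxyl react readily, whereas the last ortho hydroxyl stays locked in a strong hydrogen bond to the ester carbonyl, as is well known for 2,4,6-trihydroxyaryl carbonyl compounds.

**Step 9**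
Reactants: 14 methyl 2,4-bis[(tert-butyldimethylsilyl)oxy]-6-hydroxybenzoate; 12 2-chloro-3-methoxy-5,6-bis(3-methylbut-2-enyl)cyclohexa-2,5-diene-1,4-dione
Product: 16 methyl 2,4-bis[(tert-butyldimethylsilyl)oxy]-6-{[2-methoxy-4,5-bis(3-methylbut-2-enyl)-3,6-dioxocyclohexa-1,4-dien-1-yl]oxy}benzoate, via sodium phenoxide 15 (not isolated)
Conditions: 14 (1.2 equiv), NaH (1.1 equiv), THF, 0 °C; then 12, −20 °C to rt
Reagents that add atoms: sodium hydride, [Na+].[H-] (supplies only the sodium of 15)
Why: In this addition–elimination on a haloquinone (vinylogous acyl substitution) the phenoxide adds to the chlorine-bearing C2 and chloride leaves irreversibly, whereas addition at the methoxy-bearing C3 merely expels the better leaving aryloxide again, and since ring B is symmetric apart from these two substituents either course of events ends in the same constitution.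

**Step 10**
Reactants: 16 methyl 2,4-bis[(tert-butyldimethylsilyl)oxy]-6-{[2-methoxy-4,5-bis(3-methylbut-2-enyl)-3,6-dioxocyclohexa-1,4-dien-1-yl]oxy}benzoate
Product: 17 atrovirinone, methyl 2,4-dihydroxy-6-{[2-methoxy-4,5-bis(3-methylbut-2-enyl)-3,6-dioxocyclohexa-1,4-dien-1-yl]oxy}benzoate
Conditions: Et3N·3HF, THF, 0 °C to rt
Reagents that add atoms: none
Why: Fluoride-mediated cleavage of aryl silyl ethers with the mildly acidic Et3N·3HF generates no free phenoxide or strong base, so the aryloxyquinone, the methyl ester and the prenyl groups should stay intact.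

**Compound list**
1 | 2,3-dimethylhydroquinone | Cc1c(O)ccc(O)c1C | starting material
2 | 1,4-dimethoxy-2,3-dimethylbenzene | COc1ccc(OC)c(C)c1C | intermediate
3 | 1-bromo-2,5-dimethoxy-3,4-dimethylbenzene | COc1cc(Br)c(OC)c(C)c1C | intermediate
4 | 1,2,5-trimethoxy-3,4-dimethylbenzene | COc1cc(OC)c(OC)c(C)c1C | intermediate
5 | (2,3,6-trimethoxy-4,5-dimethylphenyl)lithium | [Li]c1c(OC)c(C)c(C)c(OC)c1OC | intermediate
6 | 1-chloro-2,3,6-trimethoxy-4,5-dimethylbenzene | COc1c(OC)c(Cl)c(OC)c(C)c1C | intermediate
7 | 1,2-bis(bromomethyl)-4-chloro-3,5,6-trimethoxybenzene | COc1c(OC)c(Cl)c(OC)c(CBr)c1CBr | intermediate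
8 | 2-methylprop-1-enylboronic acid pinacol ester | CC(C)=CB1OC(C)(C)C(C)(C)O1 | starting material
9 | 2-(bromomethyl)-4-chloro-3,5,6-trimethoxy-1-(3-methylbut-2-enyl)benzene (numbering of 7 kept) | COc1c(OC)c(Cl)c(OC)c(CBr)c1CC=C(C)C | intermediate
10 | 1-(bromomethyl)-4-chloro-3,5,6-trimethoxy-2-(3-methylbut-2-enyl)benzene (numbering of 7 kept) | COc1c(OC)c(Cl)c(OC)c(CC=C(C)C)c1CBr | intermediate
11 | 4-chloro-3,5,6-trimethoxy-1,2-bis(3-methylbut-2-enyl)benzene | COc1c(OC)c(Cl)c(OC)c(CC=C(C)C)c1CC=C(C)C | intermediate
12 | 2-chloro-3-methoxy-5,6-bis(3-methylbut-2-enyl)cyclohexa-2,5-diene-1,4-dione | COC1=C(Cl)C(=O)C(CC=C(C)C)=C(CC=C(C)C)C1=O | intermediate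
13 | methyl 2,4,6-trihydroxybenzoate | COC(=O)c1c(O)cc(O)cc1O | starting material
14 | methyl 2,4-bis[(tert-butyldimethylsilyl)oxy]-6-hydroxybenzoate | COC(=O)c1c(O)cc(O[Si](C)(C)C(C)(C)C)cc1O[Si](C)(C)C(C)(C)C | intermediate
15 | sodium 3,5-bis[(tert-butyldimethylsilyl)oxy]-2-(methoxycarbonyl)phenoxide | COC(=O)c1c([O-])cc(O[Si](C)(C)C(C)(C)C)cc1O[Si](C)(C)C(C)(C)C.[Na+] | intermediate
16 | methyl 2,4-bis[(tert-butyldimethylsilyl)oxy]-6-{[2-methoxy-4,5-bis(3-methylbut-2-enyl)-3,6-dioxocyclohexa-1,4-dien-1-yl]oxy}benzoate | COC(=O)c1c(O[Si](C)(C)C(C)(C)C)cc(O[Si](C)(C)C(C)(C)C)cc1OC1=C(OC)C(=O)C(CC=C(C)C)=C(CC=C(C)C)C1=O | intermediate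
17 | atrovirinone | COC(=O)c1c(O)cc(O)cc1OC1=C(OC)C(=O)C(CC=C(C)C)=C(CC=C(C)C)C1=O | target

**Totals**
Total step count: 10.
Longest linear sequence: 9 steps (steps 1 to 7, 9 and 10). Step 8 is a one-step side branch.

**Steps most likely to fail**

Step 6.
- Risk: solvolysis of the very electron-rich benzylic bromides, in which hydrolysis of one arm can be followed by ring closure onto the other.
- Risk: loss of both bromines at the benzylpalladium stage to give an ortho-quinodimethane that polymerises.
- Risk: 5-exo insertion of the second benzylpalladium centre into the first prenyl alkene.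
- Fallback: the same CH2–CH= bonds are formed with the polarity reversed.
  - Setting out from 7, copper-catalysed borylation (bis(pinacolato)diboron, CuI, PPh3, LiOMe, DMF, rt) should give the bis(benzylic boronate) 2,2'-[(4-chloro-3,5,6-trimethoxy-1,2-phenylene)bis(methylene)]bis(4,4,5,5-tetramethyl-1,3,2-dioxaborolane) F1, which no longer ionises or hydrolyses.
  - A twofold Suzuki–Miyaura coupling of F1 with 1-bromo-2-methylprop-1-ene (PdCl2(dppf), K3PO4, dioxane/H2O, 80 °C) comes back to the route at 11.
  - Oxidative addition then takes place at the alkenyl bromide. No benzylpalladium halide ever sits beside a second C–Br bond, and the benzyl(alkenyl)palladium species should collapse by reductive elimination before it can insert into a neighbouring alkene.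

Step 9.
- Risk: substitution by a crowded, ester-chelated phenoxide may be slow, which gives side processes time to take over.
- These side processes are base-induced tautomerisation of the prenylquinone to a quinone methide with electrocyclisation to a chromenol, silyl transfer between phenoxides, attack through a ring-A carbon, and electron transfer to the quinone.
- Fallback: the local mirror symmetry of ring A is used so that the nucleophile needs only one remote protecting group.
  - Setting out from 13, TIPSCl (1.0 equiv) and imidazole in DMF at 0 °C should silylate only the unchelated 4-hydroxyl, giving methyl 2,6-dihydroxy-4-[(triisopropylsilyl)oxy]benzoate F2, whose two remaining hydroxyls are equivalent.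
  - One equivalent of NaH in THF converts an excess of F2 into its monosodium phenoxide F3.
  - F3 displaces chloride from 12 to give methyl 2-hydroxy-6-{[2-methoxy-4,5-bis(3-methylbut-2-enyl)-3,6-dioxocyclohexa-1,4-dien-1-yl]oxy}-4-[(triisopropylsilyl)oxy]benzoate F4.
  - Et3N·3HF in THF then comes back to the route at 17.
  - The ester stays planar and hydrogen-bonded, the reacting oxygen is less shielded, and the single bulky silyl group is far from any phenoxide.

Step 7.
- Risk: the chlorine raises the oxidation potential of the ring, so oxidation or nitrate addition at the two trisubstituted alkenes may compete.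
- Risk: the ortho-related methoxy pair may be lost instead of the para pair.
- Fallback: the chemical oxidant is replaced by a two-stage electrochemical route.
  - Setting out from 11, constant-current electrolysis at a platinum anode in methanolic KOH at 0 °C should give the quinone bis(dimethyl ketal) 1-chloro-2,3,3,6,6-pentamethoxy-4,5-bis(3-methylbut-2-enyl)cyclohexa-1,4-diene F5. Addition of methanol across the para positions fixes the para-quinone pattern.
  - Mild hydrolysis with aqueous acetic acid in acetone comes back to the route at 12.

**Further compounds**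
F1 | step 6 | 2,2'-[(4-chloro-3,5,6-trimethoxy-1,2-phenylene)bis(methylene)]bis(4,4,5,5-tetramethyl-1,3,2-dioxaborolane) | COc1c(OC)c(Cl)c(OC)c(CB2OC(C)(C)C(C)(C)O2)c1CB3OC(C)(C)C(C)(C)O3
F2 | step 9 | methyl 2,6-dihydroxy-4-[(triisopropylsilyl)oxy]benzoate | COC(=O)c1c(O)cc(O[Si](C(C)C)(C(C)C)C(C)C)cc1O
F3 | step 9 | sodium 3-hydroxy-2-(methoxycarbonyl)-5-[(triisopropylsilyl)oxy]phenoxide | COC(=O)c1c(O)cc(O[Si](C(C)C)(C(C)C)C(C)C)cc1[O-].[Na+]
F4 | step 9 | methyl 2-hydroxy-6-{[2-methoxy-4,5-bis(3-methylbut-2-enyl)-3,6-dioxocyclohexa-1,4-dien-1-yl]oxy}-4-[(triisopropylsilyl)oxy]benzoate | COC(=O)c1c(O)cc(O[Si](C(C)C)(C(C)C)C(C)C)cc1OC1=C(OC)C(=O)C(CC=C(C)C)=C(CC=C(C)C)C1=O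
F5 | step 7 | 1-chloro-2,3,3,6,6-pentamethoxy-4,5-bis(3-methylbut-2-enyl)cyclohexa-1,4-diene | COC1=C(Cl)C(OC)(OC)C(CC=C(C)C)=C(CC=C(C)C)C1(OC)OC
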